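**Retrosynthetic overview**
1. Target ⇐ desilylation ⇐ angeloylation of the one free hydroxyl (C3–OH) of a 2,18-bis-silylated bicyclic alcohol.
2. Rings A and B ⇐ one cationic bicyclization (ring A closes first, ring B second, in the same event) of an acyclic (2S,3R,4R)-2-silyloxy-3,4-epoxy polyene ending in a (Z)-allylsilane; the butenolide ring is bought in and carried through.
3. Butenolide side chain ⇐ B-alkyl Suzuki coupling with 4-bromofuranone; allylsilane ⇐ carbocupration/vinylation of a terminal alkyne ⇐ propargylation of an allylic bromide.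
4. Epoxide ⇐ hydroxyl-directed threo epoxidation of an (S)-allylic alcohol; that stereocentre ⇐ D-proline-catalysed α-aminoxylation/Wittig of the aldehyde from ozonolysis of geranyl acetate.

Assumption: the target is taken as drawn, (2S,3S,4S,5S,9R,10S) in labdane numbering (C2–OH, C3–O-angelate, C18 = CH2OH, C8=C17 methylidene, C15/C16 butenolide); these locants are used throughout, and TBS = tert-butyldimethylsilyl.

**Step 1**
Reactants: 1 geranyl acetate
Product: 2 (2E)-3-methyl-6-oxohex-2-en-1-yl acetate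
Conditions: O3 (1.0 equiv), CH2Cl2/pyridine, −78 °C; then Me2S, −78 → 23 °C
Reagents that add atoms: ozone, [O-][O+]=O
Why: Chemoselective ozonolysis: the distal trisubstituted alkene is far more electron-rich than the alkene deactivated by the allylic acetate, so one equivalent of ozone cleaves only the isopropylidene end and reductive work-up gives the aldehyde; no stereocentre is formed.

**Step 2**
Reactants: 2 (2E)-3-methyl-6-oxohex-2-en-1-yl acetate; 3 2-(triphenylphosphoranylidene)propanal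
Product: 5 (2E,5S,6E)-3,7-dimethyl-8-oxo-5-[(phenylamino)oxy]octa-2,6-dien-1-yl acetate, via aminoxy aldehyde 4 (not isolated)
Conditions: D-proline (20 mol%), PhNO (0.95 equiv), DMSO, 23 °C, 30 min; then 3, CH2Cl2, 0 → 30 °C
Reagents that add atoms: nitrosobenzene, O=Nc1ccccc1
Why: Proline-catalysed enamine α-aminoxylation (O-selective nitroso aldol directed by the carboxylic acid; D-proline gives the (S) centre that becomes C2, typically above 97% ee) followed in the same flask by an E-selective Wittig olefination with the stabilised formyl ylide, which puts the future C18 trans to C2.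

**Step 3**
Reactants: 5 (2E,5S,6E)-3,7-dimethyl-8-oxo-5-[(phenylamino)oxy]octa-2,6-dien-1-yl acetate
Product: 7 (2E,5S,6E)-5,8-dihydroxy-3,7-dimethylocta-2,6-dien-1-yl acetate, via aminoxy alcohol 6 (not isolated)
Conditions: NaBH4, CeCl3·7H2O, MeOH, −40 °C; then AcOH, Zn dust, 23 °C
Reagents that add atoms: none
Why: Luche 1,2-reduction of the enal leaves the acetate alone, and zinc in acetic acid then cleaves the N–O bond reductively to free the secondary alcohol without touching the stereocentre.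

**Step 4**
Reactants: 7 (2E,5S,6E)-5,8-dihydroxy-3,7-dimethylocta-2,6-dien-1-yl acetate
Product: 8 (2E,5S)-5-hydroxy-5-[(2R,3R)-3-(hydroxymethyl)-3-methyloxiran-2-yl]-3-methylpent-2-en-1-yl acetate
Conditions: mCPBA (1.05 equiv), NaHCO3, CH2Cl2, −20 → 0 °C
Reagents that add atoms: mCPBA, OOC(=O)c1cccc(Cl)c1
Why: Hydroxyl-directed peracid epoxidation (Henbest type) under allylic 1,3-strain control: the methyl group cis to the carbinol carbon fixes the conformer with the carbinol hydrogen in the alkene plane, so the peracid is delivered syn to the C2 hydroxyl and gives the threo (2S,3R,4R) epoxy alcohol (about 95:5 expected), while the acetate-deactivated alkene reacts much more slowly.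

**Step 5**
Reactants: 8 (2E,5S)-5-hydroxy-5-[(2R,3R)-3-(hydroxymethyl)-3-methyloxiran-2-yl]-3-methylpent-2-en-1-yl acetate
Product: 9 (2E,5S)-5-(TBSO)-5-[(2R,3R)-3-(TBSO-methyl)-3-methyloxiran-2-yl]-3-methylpent-2-en-1-yl acetate
Conditions: TBSCl (2.5 equiv), imidazole, DMF, 23 °C
Reagents that add atoms: tert-butyldimethylsilyl chloride, CC(C)(C)[Si](C)(C)Cl
Why: Standard imidazole-mediated silylation caps the C2 and C18 hydroxyls, so that after cyclization the only free hydroxyl is the one at C3.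

**Step 6**
Reactants: 9 (2E,5S)-5-(TBSO)-5-[(2R,3R)-3-(TBSO-methyl)-3-methyloxiran-2-yl]-3-methylpent-2-en-1-yl acetate
Product: 10 (2E,5S)-5-(TBSO)-5-[(2R,3R)-3-(TBSO-methyl)-3-methyloxiran-2-yl]-3-methylpent-2-en-1-ol
Conditions: K2CO3 (cat.), MeOH, 0 °C
Reagents that add atoms: none
Why: Mild base-catalysed transesterification (acetate methanolysis) frees the allylic alcohol while the silyl ethers and the hindered epoxide are inert.

**Step 7**
Reactants: 10 (2E,5S)-5-(TBSO)-5-[(2R,3R)-3-(TBSO-methyl)-3-methyloxiran-2-yl]-3-methylpent-2-en-1-ol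
Product: 11 (2R,3R)-2-[(1S,3E)-5-bromo-1-(TBSO)-3-methylpent-3-en-1-yl]-3-(TBSO-methyl)-3-methyloxirane
Conditions: CBr4, PPh3, 2,6-lutidine, CH2Cl2, −30 → 0 °C
Reagents that add atoms: carbon tetrabromide, BrC(Br)(Br)Br
Why: Appel bromination converts the primary allylic alcohol into the bromide under near-neutral conditions without allylic transposition, with lutidine buffering traces of HBr.

**Step 8**
Reactants: 11 (2R,3R)-2-[(1S,3E)-5-bromo-1-(TBSO)-3-methylpent-3-en-1-yl]-3-(TBSO-methyl)-3-methyloxirane; 12 propargyl bromide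
Product: 14 (2R,3R)-2-[(1S,3E)-1-(TBSO)-3-methyloct-3-en-7-yn-1-yl]-3-(TBSO-methyl)-3-methyloxirane, via dilithiopropyne 13 (not isolated)
Conditions: 12, n-BuLi (2 equiv), TMEDA, Et2O/hexane, −78 °C; then 11, −78 → −20 °C; aq. NH4Cl
Reagents that add atoms: none
Why: Propargylation with 1,3-dilithiopropyne: the sp3 carbanion displaces the allylic bromide (SN2) and the acetylide end is protonated on work-up, giving the terminal alkyne in one step, while the low temperature spares the hindered epoxide.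

**Step 9**
Reactants: 14 (2R,3R)-2-[(1S,3E)-1-(TBSO)-3-methyloct-3-en-7-yn-1-yl]-3-(TBSO-methyl)-3-methyloxirane; 15 (trimethylsilyl)methylmagnesium chloride; 16 vinyl bromide
Product: 20 (2R,3R)-2-[(1S,3E,7Z)-1-(TBSO)-3-methyl-7-(trimethylsilylmethyl)deca-3,7,9-trien-1-yl]-3-(TBSO-methyl)-3-methyloxirane, via silylmethylcopper 17 (not isolated), via alkenylcopper 18 (not isolated), via alkenylzinc bromide 19 (not isolated)
Conditions: 15, CuBr·SMe2, Et2O/Me2S, −40 °C; 14, −25 → 0 °C; then ZnBr2, Pd(PPh3)4 (5 mol%), 16, THF, 0 → 23 °C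
Reagents that add atoms: none
Why: Syn carbocupration of the terminal alkyne (silylmethyl group to the internal carbon, copper to the terminal carbon) followed by transmetalation to zinc and stereoretentive palladium-catalysed Negishi coupling with vinyl bromide fixes the trisubstituted allylsilane with the silylmethyl group cis to the new vinyl group (future C17 cis to C11).

**Step 10**
Reactants: 20 (2R,3R)-2-[(1S,3E,7Z)-1-(TBSO)-3-methyl-7-(trimethylsilylmethyl)deca-3,7,9-trien-1-yl]-3-(TBSO-methyl)-3-methyloxirane; 21 4-bromofuran-2(5H)-one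
Product: 23 4-[(3Z,7E,10S)-10-(TBSO)-10-[(2R,3R)-3-(TBSO-methyl)-3-methyloxiran-2-yl]-8-methyl-4-(trimethylsilylmethyl)deca-3,7-dien-1-yl]furan-2(5H)-one, via alkylborane 22 (not isolated)
Conditions: 9-BBN, THF, 0 → 23 °C; then 21, Pd(dppf)Cl2 (5 mol%), AsPh3, Cs2CO3, DMF/H2O, 23 °C
Reagents that add atoms: none
Why: 9-BBN hydroborates only the monosubstituted terminus of the diene (trisubstituted alkenes are inert) with boron on the terminal carbon, and B-alkyl Suzuki–Miyaura coupling with the vinylogous acyl bromide 21 installs the butenolide without strong base or hydride.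

**Step 11**
Reactants: 23 4-[(3Z,7E,10S)-10-(TBSO)-10-[(2R,3R)-3-(TBSO-methyl)-3-methyloxiran-2-yl]-8-methyl-4-(trimethylsilylmethyl)deca-3,7-dien-1-yl]furan-2(5H)-one
Product: 24 (2S,3S,4S,5S,9R,10S)-2,18-bis(TBSO)-3-hydroxylabda-8(17),13-dien-15,16-olide
Conditions: MeAlCl2 (3 equiv), 2,6-di-tert-butyl-4-methylpyridine, CH2Cl2, −78 → −40 °C; then Et3N/MeOH, aq. KNaC4H4O6
Reagents that add atoms: none
Why: Proposed new method: a Lewis-acid-triggered epoxy-polyene bicyclization whose initiator is a bis-silylated 2,3-epoxy-1,4-diol (silyloxy group on the carbon next to the epoxide, silyloxymethyl group on the tertiary epoxide carbon), a substrate class on which this cyclization has not been shown; MeAlCl2 binds the epoxide oxygen, the tertiary C4–O bond is cleaved (the secondary C3 is further deactivated by the C2–OTBS dipole) with anti attack of the C5=C10 alkene through a chair in which C3–OAl and C2–OTBS are both equatorial, so C4 is inverted (CH2OTBS equatorial) and C5/C10 are set trans, and the C10 cation is then captured through a second chair by the (Z)-allylsilane, which places C11 equatorial at C9 and loses silicon to give the 8(17)-methylidene, the two β-oxygens being expected to make the opening more concerted and so to suppress hydride-shift ketone formation; the closest known reaction type is the MeAlCl2- or BF3-promoted cyclization of simple 2,3-epoxy polyenes terminated by an allylsilane.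

**Step 12**
Reactants: 24 (2S,3S,4S,5S,9R,10S)-2,18-bis(TBSO)-3-hydroxylabda-8(17),13-dien-15,16-olide; 25 angelic acid
Product: 27 (2S,3S,4S,5S,9R,10S)-3-angeloyloxy-2,18-bis(TBSO)-labda-8(17),13-dien-15,16-olide, via mixed anhydride 26 (not isolated)
Conditions: 25, 2,4,6-trichlorobenzoyl chloride, Et3N, toluene, 23 °C; then 24, 80 °C
Reagents that add atoms: none
Why: Yamaguchi mixed-anhydride acylation run without DMAP acylates the only free hydroxyl (C3–OH) and avoids the angelate-to-tiglate isomerisation that nucleophilic catalysts cause.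

**Step 13**
Reactants: 27 (2S,3S,4S,5S,9R,10S)-3-angeloyloxy-2,18-bis(TBSO)-labda-8(17),13-dien-15,16-olide
Product: 28 CNP0335424.2, (2S,3S,4S,5S,9R,10S)-3-angeloyloxy-2,18-dihydroxylabda-8(17),13-dien-15,16-olide
Conditions: HF·pyridine, pyridine, THF, 0 → 23 °C
Reagents that add atoms: none
Why: Fluoride-mediated desilylation with pyridine-buffered HF removes both TBS ethers under weakly acidic conditions that do not cause acyl migration, move the exocyclic alkene or open the butenolide.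

**Compound list**
1 | geranyl acetate, (2E)-3,7-dimethylocta-2,6-dien-1-yl acetate | CC(=O)OC/C=C(\C)CCC=C(C)C | starting material
2 | (2E)-3-methyl-6-oxohex-2-en-1-yl acetate | CC(=O)OC/C=C(\C)CCC=O | intermediate
3 | 2-(triphenylphosphoranylidene)propanal | CC(C=O)=P(c1ccccc1)(c1ccccc1)c1ccccc1 | starting material
4 | (2E,5S)-3-methyl-6-oxo-5-[(phenylamino)oxy]hex-2-en-1-yl acetate (not isolated) | CC(=O)OC/C=C(\C)C[C@H](ONc1ccccc1)C=O | intermediate
5 | (2E,5S,6E)-3,7-dimethyl-8-oxo-5-[(phenylamino)oxy]octa-2,6-dien-1-yl acetate | CC(=O)OC/C=C(\C)C[C@H](ONc1ccccc1)/C=C(\C)C=O | intermediate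
6 | (2E,5S,6E)-8-hydroxy-3,7-dimethyl-5-[(phenylamino)oxy]octa-2,6-dien-1-yl acetate (not isolated) | CC(=O)OC/C=C(\C)C[C@H](ONc1ccccc1)/C=C(\C)CO | intermediate
7 | (2E,5S,6E)-5,8-dihydroxy-3,7-dimethylocta-2,6-dien-1-yl acetate | CC(=O)OC/C=C(\C)C[C@H](O)/C=C(\C)CO | intermediate
8 | (2E,5S)-5-hydroxy-5-[(2R,3R)-3-(hydroxymethyl)-3-methyloxiran-2-yl]-3-methylpent-2-en-1-yl acetate | CC(=O)OC/C=C(\C)C[C@H](O)[C@@H](O1)[C@@]1(C)CO | intermediate
9 | (2E,5S)-5-(TBSO)-5-[(2R,3R)-3-(TBSO-methyl)-3-methyloxiran-2-yl]-3-methylpent-2-en-1-yl acetate | CC(=O)OC/C=C(\C)C[C@H](O[Si](C)(C)C(C)(C)C)[C@@H](O1)[C@@]1(C)CO[Si](C)(C)C(C)(C)C | intermediate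
10 | (2E,5S)-5-(TBSO)-5-[(2R,3R)-3-(TBSO-methyl)-3-methyloxiran-2-yl]-3-methylpent-2-en-1-ol | OC/C=C(\C)C[C@H](O[Si](C)(C)C(C)(C)C)[C@@H](O1)[C@@]1(C)CO[Si](C)(C)C(C)(C)C | intermediate
11 | (2R,3R)-2-[(1S,3E)-5-bromo-1-(TBSO)-3-methylpent-3-en-1-yl]-3-(TBSO-methyl)-3-methyloxirane | BrC/C=C(\C)C[C@H](O[Si](C)(C)C(C)(C)C)[C@@H](O1)[C@@]1(C)CO[Si](C)(C)C(C)(C)C | intermediate
12 | propargyl bromide (3-bromoprop-1-yne) | C#CCBr | starting material
13 | 1,3-dilithiopropyne (not isolated) | [Li]CC#C[Li] | intermediate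
14 | (2R,3R)-2-[(1S,3E)-1-(TBSO)-3-methyloct-3-en-7-yn-1-yl]-3-(TBSO-methyl)-3-methyloxirane | C#CCC/C=C(\C)C[C@H](O[Si](C)(C)C(C)(C)C)[C@@H](O1)[C@@]1(C)CO[Si](C)(C)C(C)(C)C | intermediate
15 | (trimethylsilyl)methylmagnesium chloride | C[Si](C)(C)C[Mg]Cl | starting material
16 | vinyl bromide | C=CBr | starting material
17 | (trimethylsilylmethyl)copper (not isolated) | C[Si](C)(C)C[Cu] | intermediate
18 | [(1Z,5E,8S)-8-(TBSO)-8-[(2R,3R)-3-(TBSO-methyl)-3-methyloxiran-2-yl]-6-methyl-2-(trimethylsilylmethyl)octa-1,5-dien-1-yl]copper (not isolated) | [Cu]/C=C(\C[Si](C)(C)C)CC/C=C(\C)C[C@H](O[Si](C)(C)C(C)(C)C)[C@@H](O1)[C@@]1(C)CO[Si](C)(C)C(C)(C)C | intermediate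
19 | the corresponding (1Z)-alkenylzinc bromide (not isolated) | Br[Zn]/C=C(\C[Si](C)(C)C)CC/C=C(\C)C[C@H](O[Si](C)(C)C(C)(C)C)[C@@H](O1)[C@@]1(C)CO[Si](C)(C)C(C)(C)C | intermediate
20 | (2R,3R)-2-[(1S,3E,7Z)-1-(TBSO)-3-methyl-7-(trimethylsilylmethyl)deca-3,7,9-trien-1-yl]-3-(TBSO-methyl)-3-methyloxirane | C=C/C=C(\C[Si](C)(C)C)CC/C=C(\C)C[C@H](O[Si](C)(C)C(C)(C)C)[C@@H](O1)[C@@]1(C)CO[Si](C)(C)C(C)(C)C | intermediate
21 | 4-bromofuran-2(5H)-one | O=C1OCC(Br)=C1 | starting material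
22 | 9-[(3Z,7E,10S)-10-(TBSO)-10-[(2R,3R)-3-(TBSO-methyl)-3-methyloxiran-2-yl]-8-methyl-4-(trimethylsilylmethyl)deca-3,7-dien-1-yl]-9-borabicyclo[3.3.1]nonane (not isolated) | C1CC2CCCC(C1)B2CC/C=C(\C[Si](C)(C)C)CC/C=C(\C)C[C@H](O[Si](C)(C)C(C)(C)C)[C@@H](O1)[C@@]1(C)CO[Si](C)(C)C(C)(C)C | intermediate
23 | 4-[(3Z,7E,10S)-10-(TBSO)-10-[(2R,3R)-3-(TBSO-methyl)-3-methyloxiran-2-yl]-8-methyl-4-(trimethylsilylmethyl)deca-3,7-dien-1-yl]furan-2(5H)-one | O=C1OCC(=C1)CC/C=C(\C[Si](C)(C)C)CC/C=C(\C)C[C@H](O[Si](C)(C)C(C)(C)C)[C@@H](O1)[C@@]1(C)CO[Si](C)(C)C(C)(C)C | intermediate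
24 | (2S,3S,4S,5S,9R,10S)-2,18-bis(TBSO)-3-hydroxylabda-8(17),13-dien-15,16-olide | C=C1CC[C@H]2[C@@](C)(C[C@H](O[Si](C)(C)C(C)(C)C)[C@@H](O)[C@]2(C)CO[Si](C)(C)C(C)(C)C)[C@@H]1CCC1=CC(=O)OC1 | intermediate
25 | angelic acid, (2Z)-2-methylbut-2-enoic acid | C/C=C(/C)C(=O)O | starting material
26 | angelic 2,4,6-trichlorobenzoic anhydride (not isolated) | C/C=C(/C)C(=O)OC(=O)c1c(Cl)cc(Cl)cc1Cl | intermediate
27 | (2S,3S,4S,5S,9R,10S)-3-angeloyloxy-2,18-bis(TBSO)-labda-8(17),13-dien-15,16-olide | C=C1CC[C@H]2[C@@](C)(C[C@H](O[Si](C)(C)C(C)(C)C)[C@@H](OC(=O)/C(C)=C\C)[C@]2(C)CO[Si](C)(C)C(C)(C)C)[C@@H]1CCC1=CC(=O)OC1 | intermediate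
28 | CNP0335424.2, (1S,2S,3S,4aS,5R,8aS)-3-hydroxy-1-(hydroxymethyl)-1,4a-dimethyl-6-methylidene-5-[2-(5-oxo-2,5-dihydrofuran-3-yl)ethyl]decahydronaphthalen-2-yl (2Z)-2-methylbut-2-enoate | C=C1CC[C@H]2[C@@](C)(C[C@H](O)[C@@H](OC(=O)/C(C)=C\C)[C@]2(C)CO)[C@@H]1CCC1=CC(=O)OC1 | target

**Totals**
Total steps: 13. Longest linear sequence: 13 steps (1 → 28); all other reactants are bought.

**The three steps most likely to fail**

Step 9 (carbocupration/vinylation). (Trimethylsilylmethyl)copper is a sluggish carbocupration partner, and the magnesium halides present may attack the epoxide during the long reaction time. The fallback sets out from bromide 11 and comes back at diene 20, building the allylsilane by enol phosphate cross-coupling instead. Alkylation of the dianion of methyl acetoacetate (NaH, then n-BuLi, THF, 0 °C) with 11 gives methyl (6E,9S)-9-(TBSO)-9-[(2R,3R)-3-(TBSO-methyl)-3-methyloxiran-2-yl]-7-methyl-3-oxonon-6-enoate F1. NaH and ClP(O)(OEt)2 in Et2O give, under chelation control, the (2Z)-enol phosphate F2. Coupling of F2 with 15 under Ni(acac)2 catalysis replaces the phosphate with retention and gives the (2Z)-3-(trimethylsilylmethyl) enoate F3. Reduction with i-Bu2AlH at −78 °C gives the (2Z)-allylic alcohol F4, MnO2 gives the (2Z)-enal F5, and methylenation with Ph3P=CH2 gives 20.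

Step 11 (the proposed new bicyclization). The two oxygen substituents flanking the epoxide may slow ionisation so far that rearrangement of the epoxy silyl ether to a carbonyl compound or protodesilylation of the allylsilane wins. The fallback uses only known chemistry; it sets out from geranyl acetate 1 and comes back at 24. It cyclizes an ordinary epoxide without oxygen at C2 and adds the C2 oxygen afterwards; the butenolide is attached late because it would not survive enol silane formation.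
- Allylic oxidation of 1 with SeO2 in refluxing ethanol gives (2E,6E)-3,7-dimethyl-8-oxoocta-2,6-dien-1-yl acetate F6.
- Iminium-catalysed epoxidation of this α-branched enal (9-amino-9-deoxy-epi-cinchona primary amine with a chiral phosphoric acid, aqueous H2O2; catalyst enantiomers chosen for the (2R,3S) product) gives epoxy aldehyde F7.
- NaBH4 gives epoxy alcohol F8, TBSCl/imidazole gives silyl ether F9, K2CO3/MeOH gives allylic alcohol F10, CBr4/PPh3 gives bromide F11, and 1,3-dilithiopropyne gives alkyne F12.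
- One-pot carbocupration with 15/CuBr·SMe2 and opening of oxirane gives homoallylic alcohol F13, and CBr4/PPh3 gives the primary bromide F14.
- MeAlCl2 cyclization of F14, now the established epoxy-polyene/allylsilane reaction, gives bicyclic alcohol F15.
- Dess–Martin periodinane gives ketone F16 and TBSOTf/Et3N gives silyl enol ether F17.
- Rubottom oxidation of F17 with dimethyldioxirane, which attacks the face opposite the two axial methyl groups and is followed by silyl migration, gives the 2-silyloxy ketone F18.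
- Zinc insertion (Zn, LiCl, cat. NaI) and Negishi coupling with 21 under Pd(PPh3)4 gives keto-butenolide F19.
- NaBH4/CeCl3·7H2O at −40 °C, with axial hydride delivery, gives 24.

Step 12 (angeloylation). The C3 hydroxyl sits between a silyloxy-bearing carbon and a quaternary carbon, and the hindered α-branched mixed anhydride may react too slowly or isomerise to the tiglate on prolonged heating. The fallback sets out from 24 and comes back at 27, building the angelate double bond on the molecule. Carbodiimide/DMAP esterification of 24 with the small sp3 acid 2-(diphenoxyphosphoryl)propanoic acid gives the phosphonate ester F20. An Ando-type Z-selective Horner–Wadsworth–Emmons reaction of F20 with acetaldehyde (NaI, DBU, THF, −78 → 0 °C) gives 27.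

**Further compounds**
F1 | step 9 | methyl (6E,9S)-9-(TBSO)-9-[(2R,3R)-3-(TBSO-methyl)-3-methyloxiran-2-yl]-7-methyl-3-oxonon-6-enoate | COC(=O)CC(=O)CC/C=C(\C)C[C@H](O[Si](C)(C)C(C)(C)C)[C@@H](O1)[C@@]1(C)CO[Si](C)(C)C(C)(C)C
F2 | step 9 | methyl (2Z,6E,9S)-3-(diethoxyphosphoryloxy)-9-(TBSO)-9-[(2R,3R)-3-(TBSO-methyl)-3-methyloxiran-2-yl]-7-methylnona-2,6-dienoate | COC(=O)/C=C(\OP(=O)(OCC)OCC)CC/C=C(\C)C[C@H](O[Si](C)(C)C(C)(C)C)[C@@H](O1)[C@@]1(C)CO[Si](C)(C)C(C)(C)C
F3 | step 9 | methyl (2Z,6E,9S)-9-(TBSO)-9-[(2R,3R)-3-(TBSO-methyl)-3-methyloxiran-2-yl]-7-methyl-3-(trimethylsilylmethyl)nona-2,6-dienoate | COC(=O)/C=C(\C[Si](C)(C)C)CC/C=C(\C)C[C@H](O[Si](C)(C)C(C)(C)C)[C@@H](O1)[C@@]1(C)CO[Si](C)(C)C(C)(C)C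
F4 | step 9 | (2Z,6E,9S)-9-(TBSO)-9-[(2R,3R)-3-(TBSO-methyl)-3-methyloxiran-2-yl]-7-methyl-3-(trimethylsilylmethyl)nona-2,6-dien-1-ol | OC/C=C(\C[Si](C)(C)C)CC/C=C(\C)C[C@H](O[Si](C)(C)C(C)(C)C)[C@@H](O1)[C@@]1(C)CO[Si](C)(C)C(C)(C)C
F5 | step 9 | (2Z,6E,9S)-9-(TBSO)-9-[(2R,3R)-3-(TBSO-methyl)-3-methyloxiran-2-yl]-7-methyl-3-(trimethylsilylmethyl)nona-2,6-dienal | O=C/C=C(\C[Si](C)(C)C)CC/C=C(\C)C[C@H](O[Si](C)(C)C(C)(C)C)[C@@H](O1)[C@@]1(C)CO[Si](C)(C)C(C)(C)C
F6 | step 11 | (2E,6E)-3,7-dimethyl-8-oxoocta-2,6-dien-1-yl acetate | CC(=O)OC/C=C(\C)CC/C=C(\C)C=O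
F7 | step 11 | (2E)-5-[(2R,3S)-3-formyl-3-methyloxiran-2-yl]-3-methylpent-2-en-1-yl acetate | CC(=O)OC/C=C(\C)CC[C@@H](O1)[C@@]1(C)C=O
F8 | step 11 | (2E)-5-[(2R,3R)-3-(hydroxymethyl)-3-methyloxiran-2-yl]-3-methylpent-2-en-1-yl acetate | CC(=O)OC/C=C(\C)CC[C@@H](O1)[C@@]1(C)CO
F9 | step 11 | (2E)-5-[(2R,3R)-3-(TBSO-methyl)-3-methyloxiran-2-yl]-3-methylpent-2-en-1-yl acetate | CC(=O)OC/C=C(\C)CC[C@@H](O1)[C@@]1(C)CO[Si](C)(C)C(C)(C)C
F10 | step 11 | (2E)-5-[(2R,3R)-3-(TBSO-methyl)-3-methyloxiran-2-yl]-3-methylpent-2-en-1-ol | OC/C=C(\C)CC[C@@H](O1)[C@@]1(C)CO[Si](C)(C)C(C)(C)C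
F11 | step 11 | (2R,3R)-3-[(3E)-5-bromo-3-methylpent-3-en-1-yl]-2-(TBSO-methyl)-2-methyloxirane | BrC/C=C(\C)CC[C@@H](O1)[C@@]1(C)CO[Si](C)(C)C(C)(C)C
F12 | step 11 | (2R,3R)-2-(TBSO-methyl)-2-methyl-3-[(3E)-3-methyloct-3-en-7-yn-1-yl]oxirane | C#CCC/C=C(\C)CC[C@@H](O1)[C@@]1(C)CO[Si](C)(C)C(C)(C)C
F13 | step 11 | (3Z,7E)-10-[(2R,3R)-3-(TBSO-methyl)-3-methyloxiran-2-yl]-8-methyl-4-(trimethylsilylmethyl)deca-3,7-dien-1-ol | OCC/C=C(\C[Si](C)(C)C)CC/C=C(\C)CC[C@@H](O1)[C@@]1(C)CO[Si](C)(C)C(C)(C)C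
F14 | step 11 | (2R,3R)-3-[(3E,7Z)-10-bromo-3-methyl-7-(trimethylsilylmethyl)deca-3,7-dien-1-yl]-2-(TBSO-methyl)-2-methyloxirane | BrCC/C=C(\C[Si](C)(C)C)CC/C=C(\C)CC[C@@H](O1)[C@@]1(C)CO[Si](C)(C)C(C)(C)C
F15 | step 11 | (3R,4S,5S,9R,10S)-12-bromo-18-(TBSO)-13,14,15,16-tetranorlabd-8(17)-en-3-ol | C=C1CC[C@H]2[C@@](C)(CC[C@@H](O)[C@]2(C)CO[Si](C)(C)C(C)(C)C)[C@@H]1CCBr
F16 | step 11 | (4S,5S,9R,10S)-12-bromo-18-(TBSO)-13,14,15,16-tetranorlabd-8(17)-en-3-one | C=C1CC[C@H]2[C@@](C)(CCC(=O)[C@]2(C)CO[Si](C)(C)C(C)(C)C)[C@@H]1CCBr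
F17 | step 11 | (4S,5S,9R,10S)-12-bromo-3,18-bis(TBSO)-13,14,15,16-tetranorlabda-2,8(17)-diene | C=C1CC[C@H]2[C@@](C)(CC=C(O[Si](C)(C)C(C)(C)C)[C@]2(C)CO[Si](C)(C)C(C)(C)C)[C@@H]1CCBr
F18 | step 11 | (2S,4S,5S,9R,10S)-12-bromo-2,18-bis(TBSO)-13,14,15,16-tetranorlabd-8(17)-en-3-one | C=C1CC[C@H]2[C@@](C)(C[C@H](O[Si](C)(C)C(C)(C)C)C(=O)[C@]2(C)CO[Si](C)(C)C(C)(C)C)[C@@H]1CCBr
F19 | step 11 | (2S,4S,5S,9R,10S)-2,18-bis(TBSO)-3-oxolabda-8(17),13-dien-15,16-olide | C=C1CC[C@H]2[C@@](C)(C[C@H](O[Si](C)(C)C(C)(C)C)C(=O)[C@]2(C)CO[Si](C)(C)C(C)(C)C)[C@@H]1CCC1=CC(=O)OC1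
F20 | step 12 | (2S,3S,4S,5S,9R,10S)-3-[2-(diphenoxyphosphoryl)propanoyloxy]-2,18-bis(TBSO)-labda-8(17),13-dien-15,16-olide (both epimers at the phosphonate carbon) | C=C1CC[C@H]2[C@@](C)(C[C@H](O[Si](C)(C)C(C)(C)C)[C@@H](OC(=O)C(C)P(=O)(Oc3ccccc3)Oc3ccccc3)[C@]2(C)CO[Si](C)(C)C(C)(C)C)[C@@H]1CCC1=CC(=O)OC1
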